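**Plan**

1. Numbering (eremophilane): ring A = C1–C5 and C10 (O on C3, methyls on C4 and C5); ring B = C5–C10 (C8 carbonyl, C6=C7 and C9=C10 double bonds, C11 carbinol on C7).
2. Retrosynthetic cuts, in order: the ester C(=O)–O3 bond; C7–C11 (coupling, then hydration); removal of C7 from ring B (the reverse of a one-carbon insertion) to give a fused cyclopentenone C5–C6–C8–C9–C10; then C9=C10 (aldol), C5–C6 (enolate alkylation) and C4–CH3 (cuprate addition).
3. Forward: chiral cyclohexenone (ring A) → conjugate methylation/propargylation → fused cyclopentenone → dibromocarbene inserts C7 into the C6–C8 bond, giving ring B as its 7-bromo dienone → isopropenyl coupling, hydration, desilylation, esterification.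
4. Enabling feature: ring B is a cyclohexa-2,5-dienone in which C7 lies between the carbonyl C8 and C6–H, and C5 is quaternary. The kinetic silyl dienol ether of the five-membered enone is therefore a 5,5-blocked 2-silyloxycyclopentadiene that takes up a carbene carbon at C6=C8 and cannot aromatise after ring opening; the silyl group leaves in the same step and the bromine becomes the coupling handle.
5. Stereochemistry: C3 from a lipase resolution; C4 by cuprate addition anti to the C3 silyloxy group; C5 by enolate alkylation anti to the C4 methyl; the Z-alkene from anti-carbomagnesiation of propargyl alcohol, kept by a retentive C–S coupling.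

Key step: step 8

Assumption: the hydrolase in step 2 is selected by screening so that the (R)-acetate is hydrolysed faster; with an enzyme of opposite preference the unreacted (R)-acetate would be isolated from the same resolution and cleaved by a non-selective esterase to the same alcohol 3. Compounds 1 and 17 and all named reagents are taken as commercial.

**Route**

Step 1
Reactants: 1 3-ethoxy-2-methylcyclohex-2-en-1-one
Product: 2 rac-6-acetoxy-3-ethoxy-2-methylcyclohex-2-en-1-one
Conditions: Mn(OAc)3·2H2O, benzene, reflux (Dean–Stark)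
Reagents that add atoms: manganese(III) acetate, CC(=O)[O-].CC(=O)[O-].CC(=O)[O-].[Mn+3]
Why: Mn(III)-mediated α′-acetoxylation of an enone through the Mn(III) enolate/α′-keto radical; C6 is the only enolisable α-position of the vinylogous ester, and the product is racemic.

Step 2
Reactants: 2 rac-6-acetoxy-3-ethoxy-2-methylcyclohex-2-en-1-one
Product: 3 (R)-3-ethoxy-6-hydroxy-2-methylcyclohex-2-en-1-one
Conditions: lipase (e.g. Amano PS) or esterase, pH 7 phosphate buffer/MTBE, rt, to about half conversion
Reagents that add atoms: none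
Why: Enzymatic kinetic resolution by enantioselective ester hydrolysis, a reaction type established for α′-acetoxy enones; it sets the carbinol centre that becomes C3, and the unreacted (S)-acetate is removed by chromatography.

Step 3
Reactants: 3 (R)-3-ethoxy-6-hydroxy-2-methylcyclohex-2-en-1-one
Product: 4 (R)-6-[(tert-butyldimethylsilyl)oxy]-3-ethoxy-2-methylcyclohex-2-en-1-one
Conditions: TBSCl, imidazole, DMF, rt
Reagents that add atoms: tert-butyldimethylsilyl chloride, CC(C)(C)[Si](C)(C)Cl
Why: Standard silylation of a secondary alcohol; the silyl ether protects the oxygen from the hydride, cuprate, amide base and carbene that follow.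

Step 4
Reactants: 4 (R)-6-[(tert-butyldimethylsilyl)oxy]-3-ethoxy-2-methylcyclohex-2-en-1-one
Product: 6 (R)-4-[(tert-butyldimethylsilyl)oxy]-2-methylcyclohex-2-en-1-one, via allylic alcohol 5 (not isolated)
Conditions: DIBAL-H, CH2Cl2, −78 °C; then 1 M HCl, THF, 0 °C (brief)
Reagents that add atoms: water, O
Why: Stork–Danheiser transposition: 1,2-reduction of the vinylogous ester, then acid-induced ionisation, enol-ether hydrolysis and loss of water move the carbonyl, so the silyloxy carbon ends up γ to the new enone carbonyl with its configuration untouched.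

Step 5
Reactants: 6 (R)-4-[(tert-butyldimethylsilyl)oxy]-2-methylcyclohex-2-en-1-one
Product: 8 (2R,3R,4R)-4-[(tert-butyldimethylsilyl)oxy]-2,3-dimethyl-2-(prop-2-yn-1-yl)cyclohexan-1-one, via lithium enolate 7 (not isolated)
Conditions: Me2CuLi (from MeLi, CuI), Et2O, −78 → −20 °C; then propargyl bromide, DMPU, THF, −78 → 0 °C
Reagents that add atoms: lithium dimethylcuprate, [Li+].C[Cu-]C; propargyl bromide, C#CCBr
Why: Cuprate conjugate addition then alkylation of the regiospecific enolate; the methyl group should add anti to the neighbouring silyloxy group (sets C4), and the electrophile should attack axially, anti to the new pseudoaxial C4 methyl that A(1,2) strain with the enolate methyl enforces (sets C5 with the two methyls cis).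

Step 6
Reactants: 8 (2R,3R,4R)-4-[(tert-butyldimethylsilyl)oxy]-2,3-dimethyl-2-(prop-2-yn-1-yl)cyclohexan-1-one
Product: 10 (6R,7R,7aR)-6-[(tert-butyldimethylsilyl)oxy]-7,7a-dimethyl-1,4,5,6,7,7a-hexahydro-2H-inden-2-one, via 1,4-diketone 9 (not isolated)
Conditions: (JohnPhos)Au(MeCN)SbF6 (cat.), dioxane/H2O, 60 °C; then KOH, MeOH, 60 °C
Reagents that add atoms: water, O
Why: Au(I)-catalysed Markovnikov hydration of the terminal alkyne (assisted by the neighbouring ketone) gives the methyl ketone, and hydroxide then drives the intramolecular aldol condensation onto the ring carbonyl to the conjugated cyclopentenone; no stereocentre is formed, C5 is quaternary and C4 is not α to a carbonyl, so nothing can epimerise.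

Step 7
Reactants: 10 (6R,7R,7aR)-6-[(tert-butyldimethylsilyl)oxy]-7,7a-dimethyl-1,4,5,6,7,7a-hexahydro-2H-inden-2-one
Product: 11 (6R,7R,7aS)-6-[(tert-butyldimethylsilyl)oxy]-7,7a-dimethyl-2-[(triethylsilyl)oxy]-5,6,7,7a-tetrahydro-4H-indene
Conditions: LDA (commercial solution), THF, −78 °C; TESCl; non-aqueous work-up, used at once
Reagents that add atoms: chlorotriethylsilane, CC[Si](CC)(CC)Cl
Why: Kinetic α′-deprotonation of the enone at C6 and O-silylation give the 2-silyloxycyclopentadiene; the quaternary C5 blocks 1,5-hydrogen shifts and slows dimerisation (the 7aS descriptor reflects only a change of CIP priorities, not of configuration).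

Step 8
Reactants: 11 (6R,7R,7aS)-6-[(tert-butyldimethylsilyl)oxy]-7,7a-dimethyl-2-[(triethylsilyl)oxy]-5,6,7,7a-tetrahydro-4H-indene
Product: 13 (4aS,5R,6R)-3-bromo-6-[(tert-butyldimethylsilyl)oxy]-4a,5-dimethyl-5,6,7,8-tetrahydronaphthalen-2(4aH)-one, via dibromocyclopropane 12 (not isolated)
Conditions: CHBr3, KOtBu, pentane, −30 °C → rt
Reagents that add atoms: bromoform, BrC(Br)Br
Why: tert-Butoxide α-eliminates HBr from bromoform, and the electrophilic singlet dibromocarbene adds in a concerted [2+1] step to the C6=C8 enol-ether double bond to give the 6,6-dibromo-1-silyloxybicyclo[3.1.0]hex-2-ene 12; ionisation of the endo C–Br bond is concerted with disrotatory opening of the C6–C8 bond (cyclopropyl-to-allyl cation), and the resulting 2-bromo-1-silyloxypentadienyl cation loses Et3Si+ to bromide to give the 7-bromo-cyclohexa-2,5-dienone. The closest known reaction types are the dihalocarbene one-carbon homologation of silyl enol ethers to 2-halo enones and the carbene-mediated carbon insertion into cyclopentadienes and indenes. The three-membered ring closes by [2+1] cheletropic addition and ring B then arises by two-electron electrocyclic opening, so the net event is insertion of C7 between C6 and C8 of the five-membered ring. No stereocentre is created: C6 and C8 return to sp2, the transient cyclopropane centres disappear, and C3, C4 and the non-enolisable C5 are untouched (the 4aS descriptor of 13 is a CIP effect of bromine). The step needs site selectivity for C6=C8 over C9=C10, which the donor oxygen on C8 secures (largest HOMO coefficient at C6) together with the fact that only the C6–C8 adduct opens to an oxygen-stabilised cation. It also needs the reaction to stop at the dienone, which the quaternary C5 secures because aromatisation is impossible.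

Step 9
Reactants: 13 (4aS,5R,6R)-3-bromo-6-[(tert-butyldimethylsilyl)oxy]-4a,5-dimethyl-5,6,7,8-tetrahydronaphthalen-2(4aH)-one
Product: 14 (4aR,5R,6R)-6-[(tert-butyldimethylsilyl)oxy]-4a,5-dimethyl-3-(prop-1-en-2-yl)-5,6,7,8-tetrahydronaphthalen-2(4aH)-one
Conditions: isopropenyl-B(pin), Pd(dppf)Cl2 (cat.), K3PO4, dioxane/H2O, 60 °C
Reagents that add atoms: isopropenylboronic acid pinacol ester, CC(=C)B1OC(C)(C)C(C)(C)O1
Why: Suzuki–Miyaura coupling of an α-bromo enone, a good oxidative-addition partner, under mild phosphate base that the dienone and silyl ether should tolerate.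

Step 10
Reactants: 14 (4aR,5R,6R)-6-[(tert-butyldimethylsilyl)oxy]-4a,5-dimethyl-3-(prop-1-en-2-yl)-5,6,7,8-tetrahydronaphthalen-2(4aH)-one
Product: 15 (4aR,5R,6R)-6-[(tert-butyldimethylsilyl)oxy]-3-(2-hydroxypropan-2-yl)-4a,5-dimethyl-5,6,7,8-tetrahydronaphthalen-2(4aH)-one
Conditions: Co(acac)2 (cat.), PhSiH3, O2 (1 atm), THF/i-PrOH, 0 °C → rt
Reagents that add atoms: dioxygen, O=O
Why: Mukaiyama hydration: hydrogen-atom transfer from the cobalt hydride should go to the only unhindered terminal CH2 (the ring alkenes are β-blocked by C5 or fully substituted at C10), and the tertiary allylic radical should be trapped by O2 at C11, which keeps the dienone conjugated, giving the Markovnikov alcohol.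

Step 11
Reactants: 15 (4aR,5R,6R)-6-[(tert-butyldimethylsilyl)oxy]-3-(2-hydroxypropan-2-yl)-4a,5-dimethyl-5,6,7,8-tetrahydronaphthalen-2(4aH)-one
Product: 16 (4aR,5R,6R)-6-hydroxy-3-(2-hydroxypropan-2-yl)-4a,5-dimethyl-5,6,7,8-tetrahydronaphthalen-2(4aH)-one
Conditions: HF·pyridine, THF/pyridine, 0 °C → rt
Reagents that add atoms: none
Why: Fluoride-mediated cleavage of the silyl ether under buffered conditions that should neither dehydrate the tertiary alcohol (its cation would sit next to an electron-poor alkene) nor trigger a dienone–phenol shift.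

Step 12
Reactants: 17 prop-2-yn-1-ol
Product: 18 (Z)-3-iodo-2-methylprop-2-en-1-ol
Conditions: MeMgBr, CuI (cat.), Et2O, −10 °C → rt; then I2, −20 °C
Reagents that add atoms: methylmagnesium bromide, C[Mg]Br; iodine, II
Why: Copper-catalysed anti-carbomagnesiation of the propargylic alkoxide gives a chelated alkenylmagnesium with Mg cis to CH2O, and iodinolysis with retention fixes the Z geometry needed in the ester.

Step 13
Reactants: 18 (Z)-3-iodo-2-methylprop-2-en-1-ol
Product: 19 (Z)-3-iodo-2-methylprop-2-enoic acid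
Conditions: TEMPO (cat.), PhI(OAc)2, MeCN/H2O, rt
Reagents that add atoms: water, O
Why: Oxoammonium (TEMPO) oxidation of the allylic alcohol through the aldehyde hydrate to the acid under near-neutral conditions that should leave the vinyl iodide and its geometry intact.

Step 14
Reactants: 19 (Z)-3-iodo-2-methylprop-2-enoic acid
Product: 20 (Z)-2-methyl-3-(methylsulfanyl)prop-2-enoic acid
Conditions: NaSMe (2.2 equiv), CuI (cat.), DMF, 0 °C → rt; aq. HCl work-up
Reagents that add atoms: sodium methanethiolate, C[S-].[Na+]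
Why: Copper-catalysed vinylic C–S coupling (Ullmann type) of the carboxylate salt, which proceeds with retention of alkene geometry.

Step 15
Reactants: 20 (Z)-2-methyl-3-(methylsulfanyl)prop-2-enoic acid; 16 (4aR,5R,6R)-6-hydroxy-3-(2-hydroxypropan-2-yl)-4a,5-dimethyl-5,6,7,8-tetrahydronaphthalen-2(4aH)-one
Product: 22 CNP0150028.1, via mixed anhydride 21 (not isolated)
Conditions: 2,4,6-trichlorobenzoyl chloride, Et3N, THF, 0 °C → rt; then 16, DMAP (cat.), toluene, rt
Reagents that add atoms: 2,4,6-trichlorobenzoyl chloride, ClC(=O)c1c(Cl)cc(Cl)cc1Cl (its acyl group is carried only by intermediate 21)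
Why: Yamaguchi esterification: the mixed anhydride should acylate the equatorial secondary C3–OH while the tertiary C11–OH stays inert, and avoiding an acid chloride, strong acid and free thiolate should preserve the Z geometry.

**Compound list**

1 | 3-ethoxy-2-methylcyclohex-2-en-1-one | CCOC1=C(C)C(=O)CCC1 | starting material
2 | rac-6-acetoxy-3-ethoxy-2-methylcyclohex-2-en-1-one | CCOC1=C(C)C(=O)C(OC(C)=O)CC1 | intermediate
3 | (R)-3-ethoxy-6-hydroxy-2-methylcyclohex-2-en-1-one | O[C@@H]1CCC(OCC)=C(C)C1=O | intermediate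
4 | (R)-6-[(tert-butyldimethylsilyl)oxy]-3-ethoxy-2-methylcyclohex-2-en-1-one | CC(C)(C)[Si](C)(C)O[C@@H]1CCC(OCC)=C(C)C1=O | intermediate
5 | (6R)-6-[(tert-butyldimethylsilyl)oxy]-3-ethoxy-2-methylcyclohex-2-en-1-ol (both C1 epimers) | CC(C)(C)[Si](C)(C)O[C@@H]1CCC(OCC)=C(C)C1O | intermediate
6 | (R)-4-[(tert-butyldimethylsilyl)oxy]-2-methylcyclohex-2-en-1-one | CC(C)(C)[Si](C)(C)O[C@@H]1CCC(=O)C(C)=C1 | intermediate
7 | lithium (3R,4R)-4-[(tert-butyldimethylsilyl)oxy]-2,3-dimethylcyclohex-1-en-1-olate | CC(C)(C)[Si](C)(C)O[C@@H]1CCC(O[Li])=C(C)[C@H]1C | intermediate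
8 | (2R,3R,4R)-4-[(tert-butyldimethylsilyl)oxy]-2,3-dimethyl-2-(prop-2-yn-1-yl)cyclohexan-1-one | CC(C)(C)[Si](C)(C)O[C@@H]1CCC(=O)[C@@](CC#C)(C)[C@H]1C | intermediate
9 | (2R,3R,4R)-4-[(tert-butyldimethylsilyl)oxy]-2,3-dimethyl-2-(2-oxopropyl)cyclohexan-1-one | CC(C)(C)[Si](C)(C)O[C@@H]1CCC(=O)[C@@](CC(C)=O)(C)[C@H]1C | intermediate
10 | (6R,7R,7aR)-6-[(tert-butyldimethylsilyl)oxy]-7,7a-dimethyl-1,4,5,6,7,7a-hexahydro-2H-inden-2-one | CC(C)(C)[Si](C)(C)O[C@@H]1CCC2=CC(=O)C[C@]2(C)[C@H]1C | intermediate
11 | (6R,7R,7aS)-6-[(tert-butyldimethylsilyl)oxy]-7,7a-dimethyl-2-[(triethylsilyl)oxy]-5,6,7,7a-tetrahydro-4H-indene | CC(C)(C)[Si](C)(C)O[C@@H]1CCC2=CC(O[Si](CC)(CC)CC)=C[C@]2(C)[C@H]1C | intermediate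
12 | dibromocarbene adduct of 11 across C6=C8 (6,6-dibromo-1-(triethylsilyloxy)bicyclo[3.1.0]hex-2-ene unit; ring-A and C5 centres as in 11, cyclopropane centres undefined) | CC(C)(C)[Si](C)(C)O[C@@H]1CCC2=CC3(O[Si](CC)(CC)CC)C(Br)(Br)C3[C@]2(C)[C@H]1C | intermediate
13 | (4aS,5R,6R)-3-bromo-6-[(tert-butyldimethylsilyl)oxy]-4a,5-dimethyl-5,6,7,8-tetrahydronaphthalen-2(4aH)-one | CC(C)(C)[Si](C)(C)O[C@@H]1CCC2=CC(=O)C(Br)=C[C@]2(C)[C@H]1C | intermediate
14 | (4aR,5R,6R)-6-[(tert-butyldimethylsilyl)oxy]-4a,5-dimethyl-3-(prop-1-en-2-yl)-5,6,7,8-tetrahydronaphthalen-2(4aH)-one | CC(C)(C)[Si](C)(C)O[C@@H]1CCC2=CC(=O)C(C(C)=C)=C[C@]2(C)[C@H]1C | intermediate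
15 | (4aR,5R,6R)-6-[(tert-butyldimethylsilyl)oxy]-3-(2-hydroxypropan-2-yl)-4a,5-dimethyl-5,6,7,8-tetrahydronaphthalen-2(4aH)-one | CC(C)(C)[Si](C)(C)O[C@@H]1CCC2=CC(=O)C(C(C)(C)O)=C[C@]2(C)[C@H]1C | intermediate
16 | (4aR,5R,6R)-6-hydroxy-3-(2-hydroxypropan-2-yl)-4a,5-dimethyl-5,6,7,8-tetrahydronaphthalen-2(4aH)-one | O[C@@H]1CCC2=CC(=O)C(C(C)(C)O)=C[C@]2(C)[C@H]1C | intermediate
17 | prop-2-yn-1-ol | C#CCO | starting material
18 | (Z)-3-iodo-2-methylprop-2-en-1-ol | I/C=C(/C)CO | intermediate
19 | (Z)-3-iodo-2-methylprop-2-enoic acid | I/C=C(/C)C(=O)O | intermediate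
20 | (Z)-2-methyl-3-(methylsulfanyl)prop-2-enoic acid | CS/C=C(/C)C(=O)O | intermediate
21 | (Z)-2-methyl-3-(methylsulfanyl)prop-2-enoic 2,4,6-trichlorobenzoic anhydride | CS/C=C(/C)C(=O)OC(=O)c1c(Cl)cc(Cl)cc1Cl | intermediate
22 | CNP0150028.1: the (2Z)-2-methyl-3-(methylsulfanyl)prop-2-enoate of the C6 hydroxyl of 16 (locants as in 16; 4aR,5R,6R, i.e. 3R,4R,5R in eremophilane numbering) | CS/C=C(/C)C(=O)O[C@@H]1CCC2=CC(=O)C(C(C)(C)O)=C[C@]2(C)[C@H]1C | target

**Step count and risks**

Total step count: 15. Longest linear sequence: 12 steps (steps 1–11, then step 15); the acid 20 is made in 3 steps (12–14) and joined in step 15.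

Steps most likely to fail:

1. Step 8. The carbene may add to the wrong double bond (C9=C10), tert-butoxide may cleave the silyl enol ether before cyclopropanation, or the base may degrade the bromodienone once formed. Fallback without a free carbene or strong base: from 11, Furukawa cyclopropanation (Et2Zn, CH2I2) of the enol-ether double bond would give the siloxycyclopropane F1. Oxidative ring opening with FeCl3 in DMF (Ito–Saegusa ring expansion) would give the ring-expanded β-chloro ketone F2, and NaOAc in MeOH would eliminate HCl to the unsubstituted dienone F3. Iodine/pyridine α-iodination, which starts by pyridine addition at the less substituted β-carbon C6, would give the 7-iodo dienone F4. F4 takes the place of 13 in the Suzuki coupling of step 9, and the route is rejoined at 14.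

2. Step 5. Facial selectivity in the alkylation may erode, because the silyloxy group is axial and syn to the incoming electrophile in the reactive enolate conformer, and C-alkylation of the copper/lithium enolate may be slow. Fallback with catalyst instead of substrate control: from 6, cuprate addition and trapping of the enolate with allyl chloroformate would give the allyl enol carbonate F5. Pd-catalysed decarboxylative allylation with the t-BuPHOX ligand enantiomer that reinforces attack anti to the C4 methyl would give the allyl ketone F6. Tsuji–Wacker oxidation (PdCl2, CuCl, O2, DMF/H2O) would give the diketone 9, where the route is rejoined (KOH aldol to 10).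

3. Step 10. Hydrogen-atom transfer may go to the dienone double bonds (conjugate reduction), or oxygen may trap the allylic radical at C6 instead of C11. Fallback by polar chemistry that also bypasses step 9: from 13, Luche reduction (NaBH4, CeCl3) would give the bromodienol F7. Deprotonation with MeLi, bromine–lithium exchange with t-BuLi at −78 °C and addition of acetone would give the diol F8. MnO2 would oxidise only the bis-allylic secondary alcohol back to the dienone, rejoining the route at 15.

**Further compounds**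

F1 | step 8 | siloxycyclopropane from 11 (CH2 across C6=C8) | CC(C)(C)[Si](C)(C)O[C@@H]1CCC2=CC3(O[Si](CC)(CC)CC)CC3[C@]2(C)[C@H]1C
F2 | step 8 | ring-expanded β-chloro ketone (6-chloro-9-en-8-one, eremophilane numbering) | CC(C)(C)[Si](C)(C)O[C@@H]1CCC2=CC(=O)CC(Cl)[C@]2(C)[C@H]1C
F3 | step 8 | 6-[(tert-butyldimethylsilyl)oxy]-4a,5-dimethyl-5,6,7,8-tetrahydronaphthalen-2(4aH)-one | CC(C)(C)[Si](C)(C)O[C@@H]1CCC2=CC(=O)C=C[C@]2(C)[C@H]1C
F4 | step 8 | 3-iodo-6-[(tert-butyldimethylsilyl)oxy]-4a,5-dimethyl-5,6,7,8-tetrahydronaphthalen-2(4aH)-one | CC(C)(C)[Si](C)(C)O[C@@H]1CCC2=CC(=O)C(I)=C[C@]2(C)[C@H]1C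
F5 | step 5 | allyl (3R,4R)-4-[(tert-butyldimethylsilyl)oxy]-2,3-dimethylcyclohex-1-en-1-yl carbonate | CC(C)(C)[Si](C)(C)O[C@@H]1CCC(OC(=O)OCC=C)=C(C)[C@H]1C
F6 | step 5 | (2R,3R,4R)-2-allyl-4-[(tert-butyldimethylsilyl)oxy]-2,3-dimethylcyclohexan-1-one | CC(C)(C)[Si](C)(C)O[C@@H]1CCC(=O)[C@@](CC=C)(C)[C@H]1C
F7 | step 10 | 3-bromo-6-[(tert-butyldimethylsilyl)oxy]-4a,5-dimethyl-2,4a,5,6,7,8-hexahydronaphthalen-2-ol (C2 epimers) | CC(C)(C)[Si](C)(C)O[C@@H]1CCC2=CC(O)C(Br)=C[C@]2(C)[C@H]1C
F8 | step 10 | 6-[(tert-butyldimethylsilyl)oxy]-3-(2-hydroxypropan-2-yl)-4a,5-dimethyl-2,4a,5,6,7,8-hexahydronaphthalen-2-ol (C2 epimers) | CC(C)(C)[Si](C)(C)O[C@@H]1CCC2=CC(O)C(C(C)(C)O)=C[C@]2(C)[C@H]1C
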